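**Retrosynthetic overview**

1. The central 3,4-dihydro-2H-pyran ring is cut by a retro-oxa-[4+2] across the O–CH(ring fusion) and CH(isobutenyl)–CH(ring fusion) bonds. Its atoms are the O–C4=C3 edge of the isobutenyl-side 4-oxy-2-quinolone, the CH that carries the isobutenyl group, and the two ring-fusion CH.
2. This gives the ortho-quinone-methide-type 1-oxatriene 3-(3-methylbut-2-enylidene)quinoline-2,4-dione and the pyran C3=C4 alkene of veprisine. The enabling feature is that the heterodiene O=C4–C3=CH–CH=CMe2 is the ring-opened valence isomer of veprisine's own 2,2-dimethyl-2H-pyran ring, so one achiral monomer supplies both halves and a chiral Brønsted acid sets all three stereocentres in their union.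
3. Veprisine: the pyran C3=C4 double bond comes from dehydrogenation of 3,4-dihydroveprisine, whose dimethyldihydropyran ring comes from acid-mediated annulation of 4-hydroxy-7,8-dimethoxy-1-methylquinolin-2(1H)-one with 2-methylbut-3-en-2-ol. The oxatriene is therefore not an intermediate of any step before the key step.
4. The quinolinone: the pyridone ring comes from Friedel–Crafts closure of the malonic monoamide of 2,3-dimethoxy-N-methylaniline, itself made from 2,3-dimethoxyaniline.
5. Ring order: benzene ring (bought) → pyridone ring → 2,2-dimethylpyran ring (closed saturated, then dehydrogenated) → central dihydropyran ring (last, formed as the two halves are joined).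

Key step: step 6

Assumption: the sense of asymmetric induction of the chiral phosphoric acid on this new substrate pair cannot be predicted with certainty; the acid is defined as the enantiomer that gives 12, and the first run would show which one that is.

**Step 1**
Reactants: 1 2,3-dimethoxyaniline
Product: 3 2,3-dimethoxy-N-methylaniline, via N-(methoxymethyl)-2,3-dimethoxyaniline 2 (not isolated)
Conditions: (CH2O)n, NaOMe, MeOH, rt to 50 °C; then NaBH4, reflux
Reagents that add atoms: formaldehyde (from paraformaldehyde), C=O
Why: Condensation of the aniline with formaldehyde in methanolic NaOMe should stop at the N-(methoxymethyl)amine (methanol adds to the N-methylene imine), which NaBH4 reduces through that imine, so that only one methyl group is introduced (reductive mono-N-methylation).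

**Step 2**
Reactants: 3 2,3-dimethoxy-N-methylaniline; 4 Meldrum's acid (2,2-dimethyl-1,3-dioxane-4,6-dione)
Product: 5 3-[(2,3-dimethoxyphenyl)(methyl)amino]-3-oxopropanoic acid
Conditions: toluene, 100 °C
Reagents that add atoms: none
Why: Nucleophilic acyl substitution: the secondary aniline opens Meldrum's acid at a carbonyl group and the acetonide is lost as acetone, which should give the malonic acid monoamide without a coupling reagent.

**Step 3**
Reactants: 5 3-[(2,3-dimethoxyphenyl)(methyl)amino]-3-oxopropanoic acid
Product: 6 4-hydroxy-7,8-dimethoxy-1-methylquinolin-2(1H)-one
Conditions: P2O5/MeSO3H (Eaton's reagent), 70 °C; then ice/H2O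
Reagents that add atoms: none
Why: Intramolecular Friedel–Crafts acylation at the only free position ortho to nitrogen, which is para to the 3-methoxy group, followed by enolisation to the 4-hydroxy-2-quinolone; no stereocentre is formed.

**Step 4**
Reactants: 6 4-hydroxy-7,8-dimethoxy-1-methylquinolin-2(1H)-one; 7 2-methylbut-3-en-2-ol
Product: 9 3,4-dihydroveprisine (7,8-dimethoxy-2,2,6-trimethyl-2,3,4,6-tetrahydro-5H-pyrano[3,2-c]quinolin-5-one), via 3-prenyl-4-hydroxyquinolinone 8 (not isolated)
Conditions: BF3·OEt2 (30 mol %), 1,4-dioxane, 50 °C
Reagents that add atoms: none
Why: Acid-mediated chroman annulation: the dimethylallyl cation formed from the tertiary allylic alcohol alkylates the nucleophilic C3 of the 4-hydroxy-2-quinolone at its unhindered terminus (Friedel–Crafts-type C-prenylation) to give 8, and Markovnikov addition of the 4-hydroxy group to the trisubstituted alkene then closes the 2,2-dimethyldihydropyran ring; no stereocentre is formed.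

**Step 5**
Reactants: 9 3,4-dihydroveprisine
Product: 10 veprisine (7,8-dimethoxy-2,2,6-trimethyl-2,6-dihydro-5H-pyrano[3,2-c]quinolin-5-one)
Conditions: DDQ (1.3 equiv), 1,4-dioxane, reflux
Reagents that add atoms: none
Why: DDQ dehydrogenation of a 2,2-dimethylchroman-type ring to the chromene: hydride is abstracted from pyran C4, whose cation is stabilised by the 4-alkoxy-2-quinolone as a vinylogous oxocarbenium ion, and loss of the C3 proton gives the 2H-pyran; no stereocentre is formed.

**Step 6**
Reactants: 10 veprisine (two molecules; one reacts through its ring-opened valence isomer 11)
Product: 12 the target, via oxatriene 11 (not isolated)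
Conditions: 3,3'-bis(2,4,6-triisopropylphenyl)-1,1'-binaphthyl-2,2'-diyl hydrogen phosphate (10 mol %, the enantiomer that gives 12), 5 Å MS, toluene (1.0 M), 50 °C
Reagents that add atoms: none
Why: Proposed new method: 10 is in equilibrium with a small amount of its valence isomer 11 (retro-6π-oxa-electrocyclisation, assisted by hydrogen bonding of the acid to the lactam oxygen), and the chiral phosphoric acid should bind 11 by a hydrogen bond to its quinoline C2 oxygen, lower its LUMO and so make the acid-bound heterodiene O=C4–C3=CH the species that is caught by the pyran C3=C4 double bond of a second molecule of 10 (a vinylogous enol ether, nucleophilic at pyran C3) in an asynchronous inverse-electron-demand oxa-[4+2] cycloaddition, C–C bond first and C–O bond second at the carbon that can carry vinylogous oxocarbenium character. The closest known reaction types are the chiral phosphoric acid-catalysed oxa-Diels–Alder reactions of ortho-quinone methides generated in situ with styrenes, enol ethers and enamides, and the racemic thermal hetero-Diels–Alder reactions of 3-alkylidene-quinoline-2,4-diones and of ring-opened 2H-chromenes; what is new is enantioselective catalysis of the union of a 2H-pyran with its own oxatriene. The central dihydropyran ring is closed by an intermolecular [4+2] cycloaddition (four atoms O, C4, C3 and the alkylidene carbon from 11; the two alkene carbons from 10). The two ring-fusion centres must be cis because the Z-alkene held in the pyran ring of 10 adds suprafacially; the isobutenyl-bearing centre is set relative to them by the endo approach (donor pyranoquinolinone stacked under the acceptor quinolinedione) to the isomer of 11 that ring opening delivers, with the isobutenyl group syn to the C4 carbonyl, which puts the isobutenyl group anti to the CMe2 carbon across the forming C–C bond and cis to both ring-fusion hydrogens (the exo approach to the geometrical isomer of 11 would lead to the same relative configuration); the absolute configuration is set by the chiral phosphate, whose 3,3'-aryl groups shield one face of the alkylidene carbon next to the hydrogen-bonded C2 oxygen. The step needs (a) the hetero-Diels–Alder to win over the [1,7]-hydrogen shift of 11 and the carbo-Diels–Alder dimers that follow from it, secured by working at 50 °C where that shift is slow, (b) closure through the C4 and not the C2 oxygen, the same preference for the 4-alkoxy-2-quinolone that gives the angular pyran in step 4, and (c) the head-to-tail orientation, secured by the polarity of the partners (electrophilic alkylidene carbon, nucleophilic pyran C3).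

**Compound list**

1 | 2,3-dimethoxyaniline | COc1cccc(N)c1OC | starting material
2 | N-(methoxymethyl)-2,3-dimethoxyaniline | COCNc1cccc(OC)c1OC | intermediate
3 | 2,3-dimethoxy-N-methylaniline | CNc1cccc(OC)c1OC | intermediate
4 | Meldrum's acid (2,2-dimethyl-1,3-dioxane-4,6-dione) | CC1(C)OC(=O)CC(=O)O1 | starting material
5 | 3-[(2,3-dimethoxyphenyl)(methyl)amino]-3-oxopropanoic acid | CN(C(=O)CC(=O)O)c1cccc(OC)c1OC | intermediate
6 | 4-hydroxy-7,8-dimethoxy-1-methylquinolin-2(1H)-one | COc1ccc2c(O)cc(=O)n(C)c2c1OC | intermediate
7 | 2-methylbut-3-en-2-ol | CC(C)(O)C=C | starting material
8 | 4-hydroxy-7,8-dimethoxy-1-methyl-3-(3-methylbut-2-en-1-yl)quinolin-2(1H)-one | COc1ccc2c(O)c(CC=C(C)C)c(=O)n(C)c2c1OC | intermediate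
9 | 3,4-dihydroveprisine: 7,8-dimethoxy-2,2,6-trimethyl-2,3,4,6-tetrahydro-5H-pyrano[3,2-c]quinolin-5-one | COc1ccc2c3c(c(=O)n(C)c2c1OC)CCC(C)(C)O3 | intermediate
10 | veprisine: 7,8-dimethoxy-2,2,6-trimethyl-2,6-dihydro-5H-pyrano[3,2-c]quinolin-5-one | COc1ccc2c3c(c(=O)n(C)c2c1OC)C=CC(C)(C)O3 | intermediate
11 | oxatriene: (3E)-7,8-dimethoxy-1-methyl-3-(3-methylbut-2-en-1-ylidene)quinoline-2,4(1H,3H)-dione, butenyl chain syn to the C4 carbonyl | CC(C)=C/C=C1\C(=O)c2ccc(OC)c(OC)c2N(C)C1=O | intermediate
12 | target: hetero-Diels–Alder dimer of veprisine with a cis-fused pyrano[3,2-c]pyran core, each pyran fused through its O–C=C edge to C4/C3 of a 7,8-dimethoxy-1-methylquinolin-2(1H)-one; the central dihydropyran carries the 2-methylprop-1-enyl group on the CH next to quinolone C3 (S), then the ring-fusion CH bonded to the CMe2 carbon (S), then the ring-fusion O–CH bonded to C3 of the second quinolone (R); the isobutenyl group is cis to both ring-fusion hydrogens | COc1ccc2c3c(c(=O)n(C)c2c1OC)[C@@H](C=C(C)C)[C@H]1[C@@H](O3)c2c(c3ccc(OC)c(OC)c3n(C)c2=O)OC1(C)C | target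

**Step count and risks**

Total step count: 6. Longest linear sequence: 6 steps (1 → 3 → 5 → 6 → 9 → 10 → 12).

Steps most likely to fail:

1. Step 6 (proposed new method). The alkene partner offers the acid no second binding point, so enantiofacial and endo/exo discrimination may be poor, and a racemic background cycloaddition of free 11 or acid-induced cationic oligomerisation of the pyran alkene may compete. The fallback uses known chemistry, sets out from 10 and comes back at 12. The union is run without chiral control as a domino Knoevenagel/hetero-Diels–Alder reaction: 6 and 3-methylbut-2-enal are condensed with ethylenediammonium diacetate in toluene at 100 °C in the presence of an excess of 10 as the alkene, so that the oxatriene 11 formed in situ is trapped. This should give the racemic dimer, that is 12 together with the enantiomer of 12 F1. The enantiomers are then separated by preparative HPLC on a chiral stationary phase (amylose tris(3,5-dimethylphenylcarbamate)), which delivers 12.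

2. Step 4. The dimethylallyl cation may alkylate C3 twice or attack at oxygen, and the ring may close through the C2 oxygen to the linear 4-quinolone isomer. The fallback sets out from 6 and comes back at 10, bypassing 9 and step 5. Compound 6 is condensed with 3-methylbut-2-enal (ethylenediammonium diacetate, 10 mol %, toluene, 0.1 M, 80 °C). Knoevenagel condensation at C3 should give the oxatriene 11, which is not isolated and whose isomer with the butenyl chain syn to the C4 carbonyl closes by 6π-oxa-electrocyclisation through the C4 oxygen to 10 (formal [3+3] annulation, well known for 4-hydroxy-2-quinolones and enals). New compounds on this way: none (F0).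

3. Step 3. The malonamic acid may decarboxylate to the N-methylacetanilide before the ring closes, or the strong acid may cleave the methoxy group ortho to nitrogen. The fallback sets out from 3 and comes back at 6, bypassing 5. Compound 3 is heated with one equivalent of bis(2,4,6-trichlorophenyl) malonate in diphenyl ether at 200–220 °C under neutral conditions. N-acylation should give 2,4,6-trichlorophenyl 3-[(2,3-dimethoxyphenyl)(methyl)amino]-3-oxopropanoate F2, not isolated, which cyclises onto the ring with loss of the second trichlorophenol to give 6.

**Further compounds**

F1 | step 6 | enantiomer of 12 | COc1ccc2c3c(c(=O)n(C)c2c1OC)[C@H](C=C(C)C)[C@@H]1[C@H](O3)c2c(c3ccc(OC)c(OC)c3n(C)c2=O)OC1(C)C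
F0 | step 4 | none | none
F2 | step 3 | 2,4,6-trichlorophenyl 3-[(2,3-dimethoxyphenyl)(methyl)amino]-3-oxopropanoate | CN(C(=O)CC(=O)Oc1c(Cl)cc(Cl)cc1Cl)c1cccc(OC)c1OC
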